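**Plan** (flavanone numbering O1, C2–C8a, rings A/B/C; piperidine atoms primed)
- Retrosynthesis: N–CH3, the two O-benzyl groups and N-Boc go last. Ring C is then opened at C3–C4, because C4 is an aryl ketone carbon on C4a with the C5 hydroxyl of ring A beside it and C2 carries one hydrogen plus ring B; this leads to a salicylaldehyde whose O1 bears a 1-arylvinyl group.
- Further cuts: C4–C4a (ortho-formylation), C2=C3 (ester methylenation), O1–C2 (esterification), then N–C6' and C2'–C3' of the piperidine (sulfinimine chemistry).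
- Forward: ring A is bought; the piperidine is built on its formyl carbon; ring B is attached at O1 as an ester and converted to the enol ether; the formyl group is placed on C4a; ring C closes last; N-methylation and debenzylation finish.
- Because O1 is alkenylated before ring C closes, the piperidine can only end up at C6.
- Stereochemistry: C2' (S) from (R)-tert-butanesulfinamide in the Grignard addition; C2 (S) from the chiral bisphosphine on rhodium in the ring C closure.

Key step: step 12

Remark: the sense of induction of the bisphosphine in step 12 cannot be predicted; the ligand enantiomer is chosen by checking the C2 configuration that the first run gives.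
Remark: the target has a basic amine beside a 5-hydroxyflavanone, so it is isolated at pH 7 or below and stored as a salt to avoid base-induced opening of ring C.

**Step 1**
Reactants: 1 2,4,6-trihydroxybenzaldehyde
Product: 2 2,6-dihydroxy-4-(methoxymethoxy)benzaldehyde
Conditions: MOMCl (1.0 equiv), K2CO3 (1.0 equiv), acetone, 0 °C → rt
Reagents that add atoms: chloromethyl methyl ether, COCCl
Why: Williamson-type O-alkylation in which the C4 hydroxyl, the only one not hydrogen-bonded to the formyl group and the most acidic, should react first, any bis-ether being removed by chromatography.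

**Step 2**
Reactants: 2 2,6-dihydroxy-4-(methoxymethoxy)benzaldehyde
Product: 3 2-(benzyloxy)-6-hydroxy-4-(methoxymethoxy)benzaldehyde
Conditions: BnBr (1.05 equiv), K2CO3 (1.1 equiv), acetone, rt
Reagents that add atoms: benzyl bromide, BrCc1ccccc1
Why: Williamson etherification that should stop at the mono-ether because the remaining hydroxyl is then held in a strong hydrogen bond to the aldehyde and is much less nucleophilic.

**Step 3**
Reactants: 3 2-(benzyloxy)-6-hydroxy-4-(methoxymethoxy)benzaldehyde
Product: 4 2-(allyloxy)-6-(benzyloxy)-4-(methoxymethoxy)benzaldehyde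
Conditions: allyl bromide (2 equiv), K2CO3, DMF, 60 °C
Reagents that add atoms: allyl bromide, C=CCBr
Why: Williamson etherification under more forcing conditions alkylates the chelated hydroxyl and leaves three oxygen groups that can be removed independently (acid, zerovalent palladium, hydrogenolysis).

**Step 4**
Reactants: 4 2-(allyloxy)-6-(benzyloxy)-4-(methoxymethoxy)benzaldehyde, 5 (R)-tert-butanesulfinamide
Product: 6 (R,E)-N-[2-(allyloxy)-6-(benzyloxy)-4-(methoxymethoxy)benzylidene]-2-methylpropane-2-sulfinamide
Conditions: Ti(OEt)4 (2 equiv), THF, 65 °C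
Reagents that add atoms: none
Why: Ellman condensation, in which Ti(OEt)4 activates the hindered aldehyde and takes up the water, should give the E-aldimine without touching the sulfur stereocentre.

**Step 5**
Reactants: 6 the N-sulfinyl aldimine, 7 1-bromo-4-chlorobutane
Product: 9 (R)-N-{(S)-1-[2-(allyloxy)-6-(benzyloxy)-4-(methoxymethoxy)phenyl]-5-chloropentyl}-2-methylpropane-2-sulfinamide, via 4-chlorobutylmagnesium bromide 8 (not isolated)
Conditions: 7, Mg, Et2O, 35 °C; then 6, CH2Cl2, −48 °C → rt; aq. NH4Cl
Reagents that add atoms: none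
Why: Magnesium inserts only into the C–Br bond, and the Ellman Grignard addition in a non-coordinating solvent passes through a six-membered chair transition state with magnesium on the sulfinyl oxygen, which from the (R) auxiliary should deliver the alkyl group to the face that gives the (S) carbon C2'.

**Step 6**
Reactants: 9 the chloroalkyl sulfinamide
Product: 10 (S)-2-[2-(allyloxy)-6-(benzyloxy)-4-(methoxymethoxy)phenyl]-1-[(R)-tert-butylsulfinyl]piperidine
Conditions: LiN(SiMe3)2 (1.3 equiv), THF, 0 → 50 °C
Reagents that add atoms: none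
Why: Intramolecular N-alkylation (6-exo-tet) of the sulfinamide anion by the primary chloride closes the piperidine ring without involving C2'.

**Step 7**
Reactants: 10 the N-sulfinyl piperidine
Product: 12 tert-butyl (S)-2-[2-(allyloxy)-6-(benzyloxy)-4-hydroxyphenyl]piperidine-1-carboxylate, via piperidinyl phenol 11 (not isolated)
Conditions: HCl (4 M in dioxane), MeOH, 0 °C → rt; then NaHCO3, Boc2O, THF–H2O, rt
Reagents that add atoms: di-tert-butyl dicarbonate, CC(C)(C)OC(=O)OC(=O)OC(C)(C)C
Why: Acid methanolysis cleaves the N–S bond and the MOM acetal while the allyl and benzyl ethers and the protonated benzylic amine persist, and carbamate formation with Boc2O under bicarbonate then occurs at the amine in preference to the phenol.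

**Step 8**
Reactants: 12 the N-Boc phenol, 13 4-(benzyloxy)benzoic acid
Product: 14 tert-butyl (S)-2-[2-(allyloxy)-6-(benzyloxy)-4-{[4-(benzyloxy)benzoyl]oxy}phenyl]piperidine-1-carboxylate
Conditions: EDC·HCl, DMAP (cat.), CH2Cl2, rt
Reagents that add atoms: none
Why: Steglich esterification at the only free hydroxyl joins ring B to the oxygen that becomes O1.

**Step 9**
Reactants: 14 the aryl ester
Product: 15 tert-butyl (S)-2-[2-(allyloxy)-6-(benzyloxy)-4-{1-[4-(benzyloxy)phenyl]vinyloxy}phenyl]piperidine-1-carboxylate
Conditions: Cp2TiMe2 (3 equiv), toluene–THF, 65 °C, dark; filtration through basic Al2O3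
Reagents that add atoms: dimethyltitanocene, [CH3-].[CH3-].[Ti+4].c1cc[cH-]c1.c1cc[cH-]c1
Why: Petasis methylenation, in which thermally generated Cp2Ti=CH2 adds to the ester carbonyl and the oxatitanacyclobutane collapses to the 1-aryloxy-1-arylethene, should prefer the aryl ester to the hindered tert-butyl carbamate and, being non-acidic, spares the enol ether it forms.

**Step 10**
Reactants: 15 the allyl-protected enol ether
Product: 16 tert-butyl (S)-2-[2-(benzyloxy)-4-{1-[4-(benzyloxy)phenyl]vinyloxy}-6-hydroxyphenyl]piperidine-1-carboxylate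
Conditions: Pd(PPh3)4 (5 mol %), morpholine, THF, rt
Reagents that add atoms: none
Why: Tsuji–Trost deallylation, in which zerovalent palladium ionises the aryl allyl ether and morpholine captures the allyl group, frees the C5 hydroxyl under neutral conditions that leave the enol ether, the carbamate and the benzyl ethers alone.

**Step 11**
Reactants: 16 the enol ether phenol
Product: 17 tert-butyl (S)-2-[6-(benzyloxy)-4-{1-[4-(benzyloxy)phenyl]vinyloxy}-3-formyl-2-hydroxyphenyl]piperidine-1-carboxylate
Conditions: MgCl2, Et3N, (CH2O)n, THF, 65 °C; pH 7 phosphate buffer work-up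
Reagents that add atoms: paraformaldehyde (as formaldehyde), C=O
Why: Casnati–Skattebøl ortho-formylation, in which the magnesium phenoxide delivers formaldehyde to the only free ortho position (C4a) and a second formaldehyde oxidises the benzylic alkoxide, runs in amine-buffered medium with a neutral work-up so that the acid-labile enol ether is kept.

**Step 12**
Reactants: 17 the salicylaldehyde enol ether
Product: 18 tert-butyl (S)-2-{(S)-7-(benzyloxy)-2-[4-(benzyloxy)phenyl]-5-hydroxy-4-oxochroman-6-yl}piperidine-1-carboxylate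
Conditions: [Rh(cod)2]BF4 (5 mol %), DTBM-SEGPHOS (5.5 mol %, whichever enantiomer gives 18), 2,6-di-tert-butyl-4-methylpyridine (10 mol %), ClCH2CH2Cl, 60 °C
Reagents that add atoms: none
Why: Proposed new method: oxidative addition of the formyl C–H bond to the monovalent rhodium bisphosphine cation should give an acyl hydride of trivalent rhodium, which the C5 hydroxyl can hold as a five-membered C,O-chelate while the alkene is unbound, blocking the cis site that CO de-insertion needs; rotation about C4a–C4 then brings the metal to the O1 side, the enol ether binds, hydride migrates to C2, rhodium ends on the unsubstituted C3, and reductive elimination from the seven-membered rhodacycle forms C3–C4. The closest known reactions are the rhodium-catalysed enantioselective intramolecular hydroacylations of 1,1-disubstituted alkenes and the intermolecular hydroacylations of salicylaldehydes in which the phenol suppresses decarbonylation; closure of a 2-(1-arylvinyloxy)benzaldehyde to a flavanone is not among them. Ring C closes in a formal 6-endo-trig mode with respect to the enol ether. The C2 stereocentre is set by the chiral bisphosphine, which differentiates the two faces of the enol ether in hydride insertion and reductive elimination (catalyst control; the fixed C2' centre makes the two outcomes diastereomers). The step needs anti-Markovnikov hydrometallation, secured by the 1,1-disubstitution that disfavours a tertiary rhodium alkyl at C2, and chemoselectivity over decarbonylation and enol ether hydrolysis, secured by the C5 hydroxyl and by the hindered pyridine that removes adventitious acid. Because nothing in the medium is basic enough to open ring C, neither C2 nor the C6 position of the piperidinyl group can scramble through the chalcone.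

**Step 13**
Reactants: 18 the N-Boc flavanone
Product: 20 (S)-7-(benzyloxy)-2-[4-(benzyloxy)phenyl]-5-hydroxy-6-[(S)-1-methylpiperidin-2-yl]chroman-4-one, via secondary amine 19 (not isolated)
Conditions: CF3CO2H, CH2Cl2, 0 °C; aq. NaHCO3 wash; then aq. CH2O, NaBH(OAc)3, AcOH, ClCH2CH2Cl, 0 °C → rt
Reagents that add atoms: formaldehyde, C=O
Why: Acidolysis removes the Boc group (ring A is now deactivated by conjugation with the C4 carbonyl, so the benzylic C–N bond should hold) and reductive amination with formaldehyde and NaBH(OAc)3 methylates the amine, the hydride reducing the iminium ion or any cyclic N,O-acetal with the C5 hydroxyl but not the hydrogen-bonded ketone.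

**Step 14**
Reactants: 20 the N-methyl dibenzyl ether
Product: 21 (S)-5,7-dihydroxy-2-(4-hydroxyphenyl)-6-[(S)-1-methylpiperidin-2-yl]chroman-4-one
Conditions: H2 (1 atm), 10% Pd/C, AcOH (2 equiv), EtOAc–MeOH, rt
Reagents that add atoms: none
Why: Catalytic hydrogenolysis cleaves the two aryl benzyl ethers, the acetic acid keeping the amine protonated so that it neither slows the catalyst nor acts as a base toward ring C, and neither stereocentre is touched.

**Compound list**
1 | 2,4,6-trihydroxybenzaldehyde | O=Cc1c(O)cc(O)cc1O | starting material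
2 | 2,6-dihydroxy-4-(methoxymethoxy)benzaldehyde | O=Cc1c(O)cc(OCOC)cc1O | intermediate
3 | 2-(benzyloxy)-6-hydroxy-4-(methoxymethoxy)benzaldehyde | O=Cc1c(O)cc(OCOC)cc1OCc1ccccc1 | intermediate
4 | 2-(allyloxy)-6-(benzyloxy)-4-(methoxymethoxy)benzaldehyde | O=Cc1c(OCC=C)cc(OCOC)cc1OCc1ccccc1 | intermediate
5 | (R)-tert-butanesulfinamide | CC(C)(C)[S@](N)=O | starting material
6 | (R,E)-N-[2-(allyloxy)-6-(benzyloxy)-4-(methoxymethoxy)benzylidene]-2-methylpropane-2-sulfinamide | CC(C)(C)[S@@](=O)/N=C/c1c(OCC=C)cc(OCOC)cc1OCc1ccccc1 | intermediate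
7 | 1-bromo-4-chlorobutane | ClCCCCBr | starting material
8 | 4-chlorobutylmagnesium bromide | ClCCCC[Mg]Br | intermediate
9 | (R)-N-{(S)-1-[2-(allyloxy)-6-(benzyloxy)-4-(methoxymethoxy)phenyl]-5-chloropentyl}-2-methylpropane-2-sulfinamide | CC(C)(C)[S@@](=O)N[C@@H](CCCCCl)c1c(OCC=C)cc(OCOC)cc1OCc1ccccc1 | intermediate
10 | (S)-2-[2-(allyloxy)-6-(benzyloxy)-4-(methoxymethoxy)phenyl]-1-[(R)-tert-butylsulfinyl]piperidine | CC(C)(C)[S@@](=O)N1CCCC[C@H]1c1c(OCC=C)cc(OCOC)cc1OCc1ccccc1 | intermediate
11 | 3-(allyloxy)-5-(benzyloxy)-4-[(S)-piperidin-2-yl]phenol | N1CCCC[C@H]1c1c(OCC=C)cc(O)cc1OCc1ccccc1 | intermediate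
12 | tert-butyl (S)-2-[2-(allyloxy)-6-(benzyloxy)-4-hydroxyphenyl]piperidine-1-carboxylate | CC(C)(C)OC(=O)N1CCCC[C@H]1c1c(OCC=C)cc(O)cc1OCc1ccccc1 | intermediate
13 | 4-(benzyloxy)benzoic acid | OC(=O)c1ccc(OCc2ccccc2)cc1 | starting material
14 | tert-butyl (S)-2-[2-(allyloxy)-6-(benzyloxy)-4-{[4-(benzyloxy)benzoyl]oxy}phenyl]piperidine-1-carboxylate | CC(C)(C)OC(=O)N1CCCC[C@H]1c1c(OCC=C)cc(OC(=O)c2ccc(OCc3ccccc3)cc2)cc1OCc1ccccc1 | intermediate
15 | tert-butyl (S)-2-[2-(allyloxy)-6-(benzyloxy)-4-{1-[4-(benzyloxy)phenyl]vinyloxy}phenyl]piperidine-1-carboxylate | CC(C)(C)OC(=O)N1CCCC[C@H]1c1c(OCC=C)cc(OC(=C)c2ccc(OCc3ccccc3)cc2)cc1OCc1ccccc1 | intermediate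
16 | tert-butyl (S)-2-[2-(benzyloxy)-4-{1-[4-(benzyloxy)phenyl]vinyloxy}-6-hydroxyphenyl]piperidine-1-carboxylate | CC(C)(C)OC(=O)N1CCCC[C@H]1c1c(O)cc(OC(=C)c2ccc(OCc3ccccc3)cc2)cc1OCc1ccccc1 | intermediate
17 | tert-butyl (S)-2-[6-(benzyloxy)-4-{1-[4-(benzyloxy)phenyl]vinyloxy}-3-formyl-2-hydroxyphenyl]piperidine-1-carboxylate | CC(C)(C)OC(=O)N1CCCC[C@H]1c1c(OCc2ccccc2)cc(OC(=C)c2ccc(OCc3ccccc3)cc2)c(C=O)c1O | intermediate
18 | tert-butyl (S)-2-{(S)-7-(benzyloxy)-2-[4-(benzyloxy)phenyl]-5-hydroxy-4-oxochroman-6-yl}piperidine-1-carboxylate | CC(C)(C)OC(=O)N1CCCC[C@H]1c1c(OCc2ccccc2)cc2c(c1O)C(=O)C[C@@H](c1ccc(OCc3ccccc3)cc1)O2 | intermediate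
19 | (S)-7-(benzyloxy)-2-[4-(benzyloxy)phenyl]-5-hydroxy-6-[(S)-piperidin-2-yl]chroman-4-one | N1CCCC[C@H]1c1c(OCc2ccccc2)cc2c(c1O)C(=O)C[C@@H](c1ccc(OCc3ccccc3)cc1)O2 | intermediate
20 | (S)-7-(benzyloxy)-2-[4-(benzyloxy)phenyl]-5-hydroxy-6-[(S)-1-methylpiperidin-2-yl]chroman-4-one | CN1CCCC[C@H]1c1c(OCc2ccccc2)cc2c(c1O)C(=O)C[C@@H](c1ccc(OCc3ccccc3)cc1)O2 | intermediate
21 | (S)-5,7-dihydroxy-2-(4-hydroxyphenyl)-6-[(S)-1-methylpiperidin-2-yl]chroman-4-one | CN1CCCC[C@H]1c1c(O)cc2c(c1O)C(=O)C[C@@H](c1ccc(O)cc1)O2 | target

**Step count:** 14 steps in total; the longest linear sequence is 14 steps (1 to 21).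

**Steps most likely to fail**

Step 12 (new method). The acyl rhodium hydride may lose CO instead of inserting the hindered enol ether, the cationic metal may promote hydrolysis of the enol ether, or the facial selectivity may be poor. The fallback sets out from 17 and returns at 18. It replaces the metal by a thiol-catalysed radical-chain hydroacylation (tert-dodecanethiol 0.3 equiv, 1,1'-azobis(cyclohexanecarbonitrile), chlorobenzene, 90 °C), a known way of cyclising alkenals and of adding aldehydes to enol ethers. The thiyl radical abstracts the formyl hydrogen, the aroyl radical adds 6-endo to the unsubstituted C3 (attack at C2 would leave a primary radical), and the benzylic C2 radical is quenched by the thiol. There is no control at C2, so 18 would form together with its C2 epimer, tert-butyl (S)-2-{(R)-7-(benzyloxy)-2-[4-(benzyloxy)phenyl]-5-hydroxy-4-oxochroman-6-yl}piperidine-1-carboxylate F1. Since C2' is fixed the two are diastereomers and would be separated by chromatography; base-mediated recycling of F1 is avoided because the chalcone could re-close on the C5 oxygen.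

Step 5. The two ortho ether oxygens may bind magnesium and open the chair transition state, eroding or inverting the facial selectivity, and the electron-rich hindered imine may add slowly. The fallback sets out from 4 and returns at 9, and moves the stereo-determining event to a hydride reduction.
- Grignard reagent 8 is added to aldehyde 4 (THF, 0 °C) to give 1-[2-(allyloxy)-6-(benzyloxy)-4-(methoxymethoxy)phenyl]-5-chloropentan-1-ol F2.
- Dess–Martin oxidation gives 1-[2-(allyloxy)-6-(benzyloxy)-4-(methoxymethoxy)phenyl]-5-chloropentan-1-one F3.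
- Condensation with 5 (Ti(OEt)4, THF, 70 °C) gives (R)-N-{1-[2-(allyloxy)-6-(benzyloxy)-4-(methoxymethoxy)phenyl]-5-chloropentylidene}-2-methylpropane-2-sulfinamide F4.
- Reduction with LiBH(s-Bu)3 (open transition state) or NaBH4 (cyclic transition state) is known to give opposite epimers of N-sulfinyl ketimines, so the hydride that leads to the (S) carbon is chosen to reach 9.

Step 9. Methylenation may also attack the carbamate carbonyl, conversion of the electron-rich benzoate may stall, and the enol ether may hydrolyse during isolation. The fallback sets out from 12 and returns at 15, building the enol ether by O-alkylation and elimination instead of carbonyl olefination.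
- Methyl [4-(benzyloxy)phenyl]acetate is brominated through its enolate (LiN(SiMe3)2, then N-bromosuccinimide, THF, −78 °C) to methyl 2-bromo-2-[4-(benzyloxy)phenyl]acetate F5.
- Phenol 12 is alkylated with F5 (K2CO3, DMF, rt) to tert-butyl (2S)-2-[2-(allyloxy)-6-(benzyloxy)-4-{1-[4-(benzyloxy)phenyl]-2-methoxy-2-oxoethoxy}phenyl]piperidine-1-carboxylate F6.
- LiBH4 (THF, 0 °C) reduces the ester to tert-butyl (2S)-2-[2-(allyloxy)-6-(benzyloxy)-4-{1-[4-(benzyloxy)phenyl]-2-hydroxyethoxy}phenyl]piperidine-1-carboxylate F7.
- Iodine, PPh3 and imidazole convert the alcohol to tert-butyl (2S)-2-[2-(allyloxy)-6-(benzyloxy)-4-{1-[4-(benzyloxy)phenyl]-2-iodoethoxy}phenyl]piperidine-1-carboxylate F8.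
- KOtBu (THF, 0 °C) removes the acidic benzylic hydrogen in an E2 elimination to give 15.

**Further compounds**
F1 | step 12 | tert-butyl (S)-2-{(R)-7-(benzyloxy)-2-[4-(benzyloxy)phenyl]-5-hydroxy-4-oxochroman-6-yl}piperidine-1-carboxylate | CC(C)(C)OC(=O)N1CCCC[C@H]1c1c(OCc2ccccc2)cc2c(c1O)C(=O)C[C@H](c1ccc(OCc3ccccc3)cc1)O2
F2 | step 5 | 1-[2-(allyloxy)-6-(benzyloxy)-4-(methoxymethoxy)phenyl]-5-chloropentan-1-ol (racemic) | OC(CCCCCl)c1c(OCC=C)cc(OCOC)cc1OCc1ccccc1
F3 | step 5 | 1-[2-(allyloxy)-6-(benzyloxy)-4-(methoxymethoxy)phenyl]-5-chloropentan-1-one | O=C(CCCCCl)c1c(OCC=C)cc(OCOC)cc1OCc1ccccc1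
F4 | step 5 | (R)-N-{1-[2-(allyloxy)-6-(benzyloxy)-4-(methoxymethoxy)phenyl]-5-chloropentylidene}-2-methylpropane-2-sulfinamide | CC(C)(C)[S@@](=O)N=C(CCCCCl)c1c(OCC=C)cc(OCOC)cc1OCc1ccccc1
F5 | step 9 | methyl 2-bromo-2-[4-(benzyloxy)phenyl]acetate (racemic) | COC(=O)C(Br)c1ccc(OCc2ccccc2)cc1
F6 | step 9 | tert-butyl (2S)-2-[2-(allyloxy)-6-(benzyloxy)-4-{1-[4-(benzyloxy)phenyl]-2-methoxy-2-oxoethoxy}phenyl]piperidine-1-carboxylate | CC(C)(C)OC(=O)N1CCCC[C@H]1c1c(OCC=C)cc(OC(C(=O)OC)c2ccc(OCc3ccccc3)cc2)cc1OCc1ccccc1
F7 | step 9 | tert-butyl (2S)-2-[2-(allyloxy)-6-(benzyloxy)-4-{1-[4-(benzyloxy)phenyl]-2-hydroxyethoxy}phenyl]piperidine-1-carboxylate | CC(C)(C)OC(=O)N1CCCC[C@H]1c1c(OCC=C)cc(OC(CO)c2ccc(OCc3ccccc3)cc2)cc1OCc1ccccc1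
F8 | step 9 | tert-butyl (2S)-2-[2-(allyloxy)-6-(benzyloxy)-4-{1-[4-(benzyloxy)phenyl]-2-iodoethoxy}phenyl]piperidine-1-carboxylate | CC(C)(C)OC(=O)N1CCCC[C@H]1c1c(OCC=C)cc(OC(CI)c2ccc(OCc3ccccc3)cc2)cc1OCc1ccccc1
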